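**Plan**

- Retrosynthesis: the C4 oxygen is silylated and a phenylsulfanyl group is restored at C2, then the O1–C2 and C3–C4 bonds of ring A are cut together.
- Enabling feature: ring A (dihydropyran O1–C2–C3–C4–C4a=C8a, fused through C4a=C8a to cyclohexenone ring B, C4a–C5(=O)–C6–C7–C8–C8a) is the formal [4+2] adduct of the oxadiene O1=C8a–C4a=C4 of a 2-(silyloxymethylidene)cyclohexane-1,3-dione and the C2=C3 double bond of 2-(phenylsulfanyl)nonadec-1-ene, which carries heptadecyl on C2.
- Forward: ring B is bought as cyclohexane-1,3-dione, formylated at its central carbon (future C4) and O-silylated. The chain is bought as stearoyl chloride and becomes the vinyl sulfide by thioester methylenation. Ring A closes in the cycloaddition, then the C2–S bond is reduced and the silyl ether cleaved.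
- Stereochemistry: C4 (R) comes from the chiral bis(oxazoline) complex of Cu(OTf)2 in the cycloaddition. C2 (S) comes from hydrogen-atom transfer to the C2 radical on the face opposite the C4 silyloxy group, which places heptadecyl cis to the C4 oxygen.

Key step: step 6

Assumption: silyl enol ethers of β-dicarbonyl compounds exchange silicon between their oxygens by 1,5 shift, so the silylated formyl dione is treated as one interconverting pair of isomers and drawn as the exocyclic form.

Assumption: t-Bu-box is 2,2'-(propane-2,2-diyl)bis(4-tert-butyl-4,5-dihydro-1,3-oxazole). By analogy with additions to carbonyl groups held in square-planar chelates of this ligand on divalent copper, which expose one face of the bound carbonyl carbon, the six-membered chelate is taken to do the same. The ligand used is defined as the antipode that exposes the Re face of C4 (4R).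

**Route**

Step 1
Reactants: 1 cyclohexane-1,3-dione; 2 N,N-dimethylformamide dimethyl acetal
Product: 3 2-[(dimethylamino)methylidene]cyclohexane-1,3-dione
Conditions: toluene, rt → 60 °C
Reagents that add atoms: none
Why: Aminomethylenation of the doubly activated C2 methylene of a 1,3-dione by an amide acetal should give the push–pull enaminone, which installs the future C4 at the formyl oxidation level.

Step 2
Reactants: 3 2-[(dimethylamino)methylidene]cyclohexane-1,3-dione
Product: 4 2-(hydroxymethylidene)cyclohexane-1,3-dione (enol form of 2-formylcyclohexane-1,3-dione)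
Conditions: 1 M aq HCl, THF, rt
Reagents that add atoms: water, O
Why: Acid hydrolysis of a vinylogous amide (water adds to the protonated enaminone and the amine leaves) should give the β-tricarbonyl compound as its hydrogen-bonded enol.

Step 3
Reactants: 4 2-(hydroxymethylidene)cyclohexane-1,3-dione
Product: 5 2-{[(tert-butyldimethylsilyl)oxy]methylidene}cyclohexane-1,3-dione
Conditions: TBSCl, Et3N, Et2O, 0 °C → rt; filtration under argon, no aqueous work-up
Reagents that add atoms: tert-butyldimethylsilyl chloride, CC(C)(C)[Si](C)(C)Cl
Why: O-Silylation of a vinylogous carboxylic acid, as in silyl ester formation, should put silicon on the unhindered exocyclic oxygen, and any ring-O-silyl isomer interconverts with 5 by 1,5 O-to-O silyl shift.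

Step 4
Reactants: 6 octadecanoyl chloride (stearoyl chloride); 7 benzenethiol (thiophenol)
Product: 8 S-phenyl octadecanethioate
Conditions: pyridine, CH2Cl2, 0 °C → rt
Reagents that add atoms: none
Why: Acylation of the thiol by the acid chloride with pyridine as acid scavenger is a standard thioester formation, and it brings in the heptadecyl chain with its carbonyl carbon as the future C2.

Step 5
Reactants: 8 S-phenyl octadecanethioate
Product: 9 2-(phenylsulfanyl)nonadec-1-ene
Conditions: Cp2TiMe2, toluene, 70 °C, dark; filtration through basic alumina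
Reagents that add atoms: dimethyltitanocene Cp2TiMe2, [CH3-].[CH3-].[Ti+4].c1cc[cH-]c1.c1cc[cH-]c1
Why: In this Petasis methylenation, Cp2Ti=CH2 formed on heating adds across the thioester C=O and cycloreverts, so the double bond is placed at the terminal position under non-acidic conditions without any regioselective enolisation of a methyl ketone.

Step 6
Reactants: 5 2-{[(tert-butyldimethylsilyl)oxy]methylidene}cyclohexane-1,3-dione; 9 2-(phenylsulfanyl)nonadec-1-ene
Product: 11 (2S,4R)-4-[(tert-butyldimethylsilyl)oxy]-2-heptadecyl-2-(phenylsulfanyl)-2,3,4,6,7,8-hexahydro-5H-chromen-5-one, via 2-[(tert-butyldimethylsilyl)oxy]-6-oxocyclohex-1-ene-1-carbaldehyde 10 (not isolated)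
Conditions: Cu(OTf)2 (10 mol %), t-Bu-box (11 mol %, in the antipode that leads to the 4R series), 4 Å MS, CH2Cl2, −40 → 0 °C
Reagents that add atoms: none
Why: Proposed new method: the two ring carbonyls of a cyclohexane-1,3-dione point away from each other on either side of the exocyclic carbon and cannot share one metal, so two-point binding to [Cu(t-Bu-box)](OTf)2 is expected through the exocyclic oxygen and one ring carbonyl after the 1,5 silyl shift of 5 to the formyl enone 10, which places the reacting carbon C4 inside a planar six-membered chelate next to the ligand. The nucleophilic CH2 terminus of 9 (C3) should then add to C4 and the enol oxygen O1 close onto the resulting thionium carbon C2 with return of silicon to the C4 oxygen, a polar, asynchronous inverse-demand oxa-[4+2] whose closest known relatives are the hetero-Diels–Alder reactions of chelating unsaturated carbonyl compounds with enol ethers and vinyl sulfides under Cu(OTf)2/bis(oxazoline) catalysis, the thermal [4+2] additions of alkoxymethylidene-1,3-dicarbonyl compounds to the same alkenes, and Mukaiyama-type additions to carbonyl groups chelated by the same catalysts. Ring A closes as the six-membered adduct, in the stepwise limit by 6-exo-trig attack of O1 on the thionium ion. C4 is set by the ligand, whose tert-butyl group has to cover the Si face so that C3 bonds to the Re face (4R), while C2 follows from the sulfur-endo geometry of closure and is of no consequence because it is reset in step 7. Regiochemistry is secured by the polarity of the partners (electron-rich CH2 to the electrophilic carbon, sulfur-stabilised cation to oxygen), and because the dione is symmetric no choice between its two ring carbonyls is needed.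

Step 7
Reactants: 11 (2S,4R)-4-[(tert-butyldimethylsilyl)oxy]-2-heptadecyl-2-(phenylsulfanyl)-2,3,4,6,7,8-hexahydro-5H-chromen-5-one
Product: 12 (2S,4R)-4-[(tert-butyldimethylsilyl)oxy]-2-heptadecyl-2,3,4,6,7,8-hexahydro-5H-chromen-5-one
Conditions: Bu3SnH, AIBN, toluene, 85 °C
Reagents that add atoms: none
Why: In this radical desulfurisation of an O,S-ketal, the Bu3Sn radical removes the phenylsulfanyl group to give the C2 radical next to O1, and Bu3SnH should deliver hydrogen axially on the face opposite the 1,3-related C4 silyloxy group, so heptadecyl ends up equatorial and cis to the C4 oxygen (2S) whichever C2 epimer of 11 is used.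

Step 8
Reactants: 12 (2S,4R)-4-[(tert-butyldimethylsilyl)oxy]-2-heptadecyl-2,3,4,6,7,8-hexahydro-5H-chromen-5-one
Product: 13 (2S,4R)-2-heptadecyl-4-hydroxy-2,3,4,6,7,8-hexahydro-5H-chromen-5-one
Conditions: TBAF, AcOH, THF, 0 °C → rt
Reagents that add atoms: none
Why: Fluoride cleavage of the silyl ether, buffered with acetic acid so that neither base-induced opening of the vinylogous ester nor acid-induced ionisation at C4 intervenes, should free the alcohol without touching either stereocentre.

**Compound list**

1 | cyclohexane-1,3-dione | O=C1CCCC(=O)C1 | starting material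
2 | N,N-dimethylformamide dimethyl acetal | COC(OC)N(C)C | starting material
3 | 2-[(dimethylamino)methylidene]cyclohexane-1,3-dione | CN(C)C=C1C(=O)CCCC1=O | intermediate
4 | 2-(hydroxymethylidene)cyclohexane-1,3-dione (enol form of 2-formylcyclohexane-1,3-dione) | OC=C1C(=O)CCCC1=O | intermediate
5 | 2-{[(tert-butyldimethylsilyl)oxy]methylidene}cyclohexane-1,3-dione | CC(C)(C)[Si](C)(C)OC=C1C(=O)CCCC1=O | intermediate
6 | octadecanoyl chloride (stearoyl chloride) | CCCCCCCCCCCCCCCCCC(=O)Cl | starting material
7 | benzenethiol (thiophenol) | Sc1ccccc1 | starting material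
8 | S-phenyl octadecanethioate | CCCCCCCCCCCCCCCCCC(=O)Sc1ccccc1 | intermediate
9 | 2-(phenylsulfanyl)nonadec-1-ene | C=C(CCCCCCCCCCCCCCCCC)Sc1ccccc1 | intermediate
10 | 2-[(tert-butyldimethylsilyl)oxy]-6-oxocyclohex-1-ene-1-carbaldehyde (ring-O-silyl isomer of 5, not isolated) | O=CC1=C(O[Si](C)(C)C(C)(C)C)CCCC1=O | intermediate
11 | (2S,4R)-4-[(tert-butyldimethylsilyl)oxy]-2-heptadecyl-2-(phenylsulfanyl)-2,3,4,6,7,8-hexahydro-5H-chromen-5-one (sulfur cis to the silyloxy group) | CCCCCCCCCCCCCCCCC[C@]1(Sc2ccccc2)C[C@@H](O[Si](C)(C)C(C)(C)C)C2=C(CCCC2=O)O1 | intermediate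
12 | (2S,4R)-4-[(tert-butyldimethylsilyl)oxy]-2-heptadecyl-2,3,4,6,7,8-hexahydro-5H-chromen-5-one (heptadecyl cis to the silyloxy group) | CCCCCCCCCCCCCCCCC[C@H]1C[C@@H](O[Si](C)(C)C(C)(C)C)C2=C(CCCC2=O)O1 | intermediate
13 | (2S,4R)-2-heptadecyl-4-hydroxy-2,3,4,6,7,8-hexahydro-5H-chromen-5-one (2,4-cis) | CCCCCCCCCCCCCCCCC[C@H]1C[C@@H](O)C2=C(CCCC2=O)O1 | target

**Step count and risks**

Total steps: 8. Longest linear sequence: 6 steps (steps 1, 2, 3, 6, 7, 8, from 1 to 13); the vinyl sulfide branch (steps 4, 5) joins at step 6.

Steps most likely to fail: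

1. Step 6 (new method). Turnover may be slow because the oxygen-substituted heterodiene is a weak electrophile, or because silicon is lost from the chelated substrate and the tricarbonyl enolate stays on copper. One-point binding may give poor facial selectivity at C4. The C4 silyloxy group may be eliminated after the first bond has formed. Fallback, all known chemistry: from 5 and 9 the cycloaddition is run without chiral control, as the thermal inverse-demand [4+2] addition of oxymethylidene-1,3-dicarbonyl compounds to vinyl sulfides (toluene, 90 °C, 5 mol % Eu(fod)3). This should give the racemic (2S*,4R*)-cycloadduct F1. Bu3SnH/AIBN as in step 7 should give the racemic cis silyl ether F2, and TBAF/AcOH the racemic cis alcohol F3. Lipase-catalysed acylation (Burkholderia cepacia lipase, vinyl acetate, tert-butyl methyl ether, 35 °C) is then used; the empirical rule for secondary alcohols predicts reaction of the 4R enantiomer, giving (2S,4R)-2-heptadecyl-5-oxo-3,4,5,6,7,8-hexahydro-2H-chromen-4-yl acetate F4 beside unchanged (2R,4S)-alcohol. After chromatographic separation, K2CO3/MeOH at 0 °C releases 13, where the fallback rejoins the route.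

2. Step 7. Hydrogen transfer to the flattened C2 radical may discriminate poorly between the two faces, or ring A may open by β-scission of C3–C4 (which would give a stabilised C4 radical) before hydrogen transfer. Fallback: from 11 the last two operations are inverted and the control element is changed from steric shielding to conformational locking. TBAF/AcOH first gives (2S,4R)-2-heptadecyl-4-hydroxy-2-(phenylsulfanyl)-2,3,4,6,7,8-hexahydro-5H-chromen-5-one F5. Its O–H···O=C5 hydrogen bond should hold the C4 oxygen pseudoequatorial and fix one half-chair. Reduction of F5 with Bu3SnH/AIBN at higher hydride concentration then relies on axial hydrogen delivery to that locked conformer (heptadecyl equatorial, cis to OH) and gives 13 directly.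

3. Step 3. The vinylogous silyl ester may hydrolyse or transfer silicon during isolation, so that free enol, which binds copper irreversibly, is carried into step 6. Fallback: from 4 the more robust triisopropylsilyl series is used. Chlorotri(propan-2-yl)silane/Et3N should give 2-({[tri(propan-2-yl)silyl]oxy}methylidene)cyclohexane-1,3-dione F6. The conditions of steps 6 and 7 should give the cycloadduct F7 and the reduced silyl ether F8. TBAF in THF at rt then removes the silyl group and gives 13.

Further compounds
F1 | step 6 | racemic (2S*,4R*)-4-[(tert-butyldimethylsilyl)oxy]-2-heptadecyl-2-(phenylsulfanyl)-2,3,4,6,7,8-hexahydro-5H-chromen-5-one | CCCCCCCCCCCCCCCCC[C@]1(Sc2ccccc2)C[C@@H](O[Si](C)(C)C(C)(C)C)C2=C(CCCC2=O)O1.CCCCCCCCCCCCCCCCC[C@@]1(Sc2ccccc2)C[C@H](O[Si](C)(C)C(C)(C)C)C2=C(CCCC2=O)O1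
F2 | step 6 | racemic (2S*,4R*)-4-[(tert-butyldimethylsilyl)oxy]-2-heptadecyl-2,3,4,6,7,8-hexahydro-5H-chromen-5-one | CCCCCCCCCCCCCCCCC[C@H]1C[C@@H](O[Si](C)(C)C(C)(C)C)C2=C(CCCC2=O)O1.CCCCCCCCCCCCCCCCC[C@@H]1C[C@H](O[Si](C)(C)C(C)(C)C)C2=C(CCCC2=O)O1
F3 | step 6 | racemic (2S*,4R*)-2-heptadecyl-4-hydroxy-2,3,4,6,7,8-hexahydro-5H-chromen-5-one | CCCCCCCCCCCCCCCCC[C@H]1C[C@@H](O)C2=C(CCCC2=O)O1.CCCCCCCCCCCCCCCCC[C@@H]1C[C@H](O)C2=C(CCCC2=O)O1
F4 | step 6 | (2S,4R)-2-heptadecyl-5-oxo-3,4,5,6,7,8-hexahydro-2H-chromen-4-yl acetate | CCCCCCCCCCCCCCCCC[C@H]1C[C@@H](OC(C)=O)C2=C(CCCC2=O)O1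
F5 | step 7 | (2S,4R)-2-heptadecyl-4-hydroxy-2-(phenylsulfanyl)-2,3,4,6,7,8-hexahydro-5H-chromen-5-one | CCCCCCCCCCCCCCCCC[C@]1(Sc2ccccc2)C[C@@H](O)C2=C(CCCC2=O)O1
F6 | step 3 | 2-({[tri(propan-2-yl)silyl]oxy}methylidene)cyclohexane-1,3-dione | CC(C)[Si](OC=C1C(=O)CCCC1=O)(C(C)C)C(C)C
F7 | step 3 | (2S,4R)-2-heptadecyl-2-(phenylsulfanyl)-4-{[tri(propan-2-yl)silyl]oxy}-2,3,4,6,7,8-hexahydro-5H-chromen-5-one | CCCCCCCCCCCCCCCCC[C@]1(Sc2ccccc2)C[C@@H](O[Si](C(C)C)(C(C)C)C(C)C)C2=C(CCCC2=O)O1
F8 | step 3 | (2S,4R)-2-heptadecyl-4-{[tri(propan-2-yl)silyl]oxy}-2,3,4,6,7,8-hexahydro-5H-chromen-5-one | CCCCCCCCCCCCCCCCC[C@H]1C[C@@H](O[Si](C(C)C)(C(C)C)C(C)C)C2=C(CCCC2=O)O1
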